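| flask | substrate | partner | free catalyst | remark | time |
|---|---|---|---|---|---|
| maple | 0.50 mM | 2 equiv | 4.5 mol% | run made earlier |  |
| oak | 0.50 mM | 2 equiv | 10 mol% | run made earlier |  |
| flask | 0.50 mM | 2.00 equiv | 6.7 mol% |  | 4.0 min |

- maple (time / min: target / %, substrate / %): 0.667: 28.5, 71.1; 1.50: 30.7, 68.6; 3.00: 31.6, 69.1; 5.00: 30.7, 69.1
- oak (time / min: target / %, substrate / %): 0.417: 48.3, 53.4; 0.833: 55.4, 45.2; 2.00: 56.9, 43.5; 5.00: 57.3, 43.6

(scatter of a reading: 0.5 percentage points)

1. the target in the flask at 4.0 min, as a percentage of the substrate charged
2. the substrate in the flask at 4.0 min, as a percentage of the substrate charged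



Start with the easy step: in the maple run, divide the first target reading by its time, which gives an average rate of 0.427 min⁻¹ as a fraction of the charge. Between the first two readings the rate is 0.0264 min⁻¹, a rough reading that is slower by a factor of 16.2.

Now split that factor. Taking the rate as first order in each, the substrate left accounts for at most 1.46, and partner, if used one for one with target, for 1.18. That leaves 9.39, so read the stop as lost catalyst activity.

Treat the rate as first order in substrate (pseudo-first-order, with active catalyst as a falling factor). The logarithm of the fraction left then falls with the active catalyst, and if each catalyst lasts equally long, the accumulated fall scales with the loading. Maple gives 8.21 and oak gives 8.30. Take their mean, 8.26, as the reach: minus the natural logarithm of the fraction of substrate left at the stop, per loading of free catalyst, with substrate charge and partner equivalents held.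

For the flask, my reckoning leaves 57.5% of the substrate. The forecast says 43% target and 57.2% substrate, reasoning that “The plateau depends on catalyst loading, so this is catalyst death”; my figure is 0.31 percentage points higher.

The flask gives 43.1% target and 56.9% substrate.

    catalyst intermediate A → spent catalyst (k = 0.190 s⁻¹)
    catalyst intermediate B → free catalyst + target (k = 180 s⁻¹)
    partner + free catalyst → catalyst intermediate A (k = 660 M⁻¹ s⁻¹)
    substrate + catalyst intermediate A ⇌ catalyst intermediate B (K = 12000 M⁻¹, k = 3200 M⁻¹ s⁻¹)

At 4.00 min, spent catalyst in the flask stands at >99.9% of the catalyst charged, while 57% of the substrate remains: this flask has stopped, not merely slowed. Its own reach is 8.41, beside 8.26 from the two runs.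

Take a neighbouring flask, like this one but with 11 mol% of free catalyst. The reach 8.26 leaves 40.3% of the substrate there; the computed neighbouring flask holds 39.7% substrate and 60.3% target.

(The runs come from a simulation with constants of no real substance; scatter was added.)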